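Retrosynthesis: the bond from C6 of the chromone to the side-chain CH2 is cut first (sp2–sp3 cross-coupling). The dihydropyranone is then opened at two bonds at once, ring O–C(enol ether) and C(=O)–CH=, to a terminal alkyne and a 3-hydroxybutanoyl donor; the chromone ring is bought intact.
Enabling feature: in the 2,3-dihydro-4H-pyran-4-one, ring oxygen O1 and carbonyl carbon C4 are 1,3-related through C2(H)(CH3) and C3H2, which is a β-hydroxy acyl unit. C5=C6 is an oxygen-bearing enone pair at the oxidation level of an alkyne, so a C≡C unit can be annulated onto an O–C–C–C(=O) unit in a formal [4+2] event.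
Forward: hydroxy ester → silyl-protected chiral alkyne; alkyne + unprotected β-hydroxy Weinreb amide → dihydropyranone in one flask (the only ring made); alcohol → iodide → alkylzinc; Negishi coupling with the C6-iodinated, O5-protected chromone; acetal removal.
Stereochemistry: no stereocenter is created. The side-chain methyl center is bought as an (R)-3-hydroxy-2-methylpropanoate ester and the ring methyl center as an (S)-3-hydroxybutanoate ester. Every step after ring formation is neutral or acidic, so neither center can epimerize by retro-oxa-Michael opening or γ-enolization.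

Key step: step 4

Step 1
Reactants: 1 methyl (R)-3-hydroxy-2-methylpropanoate
Product: 2 methyl (R)-3-[(tert-butyldimethylsilyl)oxy]-2-methylpropanoate
Conditions: TBSCl (1.1 equiv), imidazole (1.5 equiv), CH2Cl2, 0 °C to rt
Reagents that add atoms: tert-butyldimethylsilyl chloride, CC(C)(C)[Si](C)(C)Cl
Why: Imidazole-mediated silyl ether formation masks the primary hydroxyl for the hydride and organolithium steps that follow, and the α-stereocenter of the ester is not touched.

Step 2
Reactants: 2 methyl (R)-3-[(tert-butyldimethylsilyl)oxy]-2-methylpropanoate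
Product: 4 (S)-tert-butyldimethyl[(2-methylbut-3-yn-1-yl)oxy]silane, via aldehyde 3 (not isolated)
Conditions: i-Bu2AlH (1.05 equiv), CH2Cl2, –78 °C; then MeOH, K2CO3 (3 equiv), dimethyl (1-diazo-2-oxopropyl)phosphonate (1.3 equiv), –78 °C to rt
Reagents that add atoms: dimethyl (1-diazo-2-oxopropyl)phosphonate, CC(=O)C(=[N+]=[N-])P(=O)(OC)OC
Why: Partial reduction of the ester to the aluminium hemiacetal followed by in-flask Seyferth–Gilbert homologation in its Ohira–Bestmann form (olefination by the diazomethylphosphonate anion, loss of N2, 1,2-hydrogen shift of the alkylidene carbene) should give the terminal alkyne without isolating the epimerizable aldehyde, so the purchased stereocenter is carried over unchanged.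

Step 3
Reactants: 5 ethyl (S)-3-hydroxybutanoate
Product: 6 (S)-3-hydroxy-N-methoxy-N-methylbutanamide
Conditions: MeNHOMe·HCl (1.5 equiv), i-PrMgCl (4.5 equiv), THF, –20 °C to 0 °C
Reagents that add atoms: N,O-dimethylhydroxylamine hydrochloride, CNOC.Cl
Why: Aminolysis of the ester by the chloromagnesium amide of N,O-dimethylhydroxylamine (Weinreb amide formation) tolerates the free hydroxyl as its magnesium alkoxide and leaves the carbinol stereocenter from the chiral pool untouched.

Step 4
Reactants: 4 (S)-tert-butyldimethyl[(2-methylbut-3-yn-1-yl)oxy]silane; 6 (S)-3-hydroxy-N-methoxy-N-methylbutanamide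
Product: 12 (S)-6-[(R)-1-hydroxypropan-2-yl]-2-methyl-2,3-dihydro-4H-pyran-4-one, via lithium acetylide 7 (not isolated), via chloromagnesium alkoxide 8 (not isolated), via tetrahedral adduct 9 (not isolated), via hydroxy ynone 10 (not isolated), via silyl ether 11 (not isolated)
Conditions: 4 (1.1 equiv), n-BuLi (1.1 equiv), THF, –78 °C; 6 (1.0 equiv) pretreated with i-PrMgCl (1.0 equiv), THF, –40 °C, added by cannula, –78 °C to 0 °C; then TsOH·H2O (6 equiv), MeOH, –20 °C to rt (40 °C if needed)
Reagents that add atoms: none
Why: Acetylide 7 adds to the amide carbonyl of alkoxide 8 and the N-methoxy chelate holds tetrahedral adduct 9 so that no second addition occurs; acid then releases β-hydroxy ynone 10, whose protonated (or methanol-adducted) ynone is attacked by the secondary hydroxyl at the alkyne carbon β to the carbonyl, and the methanolic acid finally cleaves the primary silyl ether of 11. The closest known reaction types are the Weinreb ynone synthesis with alkynyllithiums on unprotected β-hydroxy amides and the acid-mediated cycloisomerization of β-hydroxy ynones to 2,3-dihydro-4H-pyran-4-ones, here run in one flask as a formal [4+2] annulation. The dihydropyranone ring closes in the 6-endo-dig mode. No new stereocenter is formed: the ring methyl center comes from 5 and the side-chain center from 1, no bond to either is made or broken, and the acidic closure avoids base-induced retro-oxa-Michael opening (loss of the ring center) and propargyl–allenyl isomerization (loss of the side-chain center). The step needs single addition and 6-endo over 5-exo closure, which the Weinreb chelate and the polarization of the ynone (oxygen attack at the β-carbon) secure, while the primary oxygen could only close a four-membered ring and so does not compete.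

Step 5
Reactants: 12 (S)-6-[(R)-1-hydroxypropan-2-yl]-2-methyl-2,3-dihydro-4H-pyran-4-one
Product: 13 (S)-6-[(S)-1-iodopropan-2-yl]-2-methyl-2,3-dihydro-4H-pyran-4-one
Conditions: PPh3 (1.3 equiv), imidazole (1.5 equiv), I2 (1.3 equiv), CH2Cl2, 0 °C to rt, dark
Reagents that add atoms: iodine, II
Why: Appel-type iodination through the alkoxyphosphonium salt is an SN2 displacement at the CH2 group under near-neutral conditions, so neither the adjacent stereocenter (only its descriptor changes) nor the base-sensitive dihydropyranone is disturbed.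

Step 6
Reactants: 14 eugenin (5-hydroxy-7-methoxy-2-methyl-4H-chromen-4-one)
Product: 15 5-hydroxy-6-iodo-7-methoxy-2-methyl-4H-chromen-4-one
Conditions: BnMe3N·ICl2 (1.1 equiv), CaCO3 (1.5 equiv), CH2Cl2/MeOH (5:2), rt
Reagents that add atoms: benzyltrimethylammonium dichloroiodate, C[N+](C)(C)Cc1ccccc1.Cl[I-]Cl
Why: Electrophilic aromatic iodination of the phloroglucinol-type ring should be directed by the chelated 5-hydroxyl to its free ortho position C6, as is typical of 5-hydroxy-7-alkoxychromones and -flavones, while the buffered medium leaves the pyranone ring untouched.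

Step 7
Reactants: 15 5-hydroxy-6-iodo-7-methoxy-2-methyl-4H-chromen-4-one
Product: 17 6-iodo-7-methoxy-5-(methoxymethoxy)-2-methyl-4H-chromen-4-one, via sodium phenoxide 16 (not isolated)
Conditions: NaH (1.05 equiv), DMF, 0 °C; then MOMCl (1.5 equiv), 0 °C to rt
Reagents that add atoms: chloromethyl methyl ether, COCCl
Why: Williamson-type O-alkylation of the phenoxide with the reactive chloromethyl ether overcomes the hydrogen bond to the C4 carbonyl and removes the acidic proton that would quench the organozinc reagent of the next step.

Step 8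
Reactants: 13 (S)-6-[(S)-1-iodopropan-2-yl]-2-methyl-2,3-dihydro-4H-pyran-4-one; 17 6-iodo-7-methoxy-5-(methoxymethoxy)-2-methyl-4H-chromen-4-one
Product: 19 7-methoxy-5-(methoxymethoxy)-2-methyl-6-[(2R)-2-[(2S)-2-methyl-4-oxo-3,4-dihydro-2H-pyran-6-yl]propyl]-4H-chromen-4-one, via alkylzinc iodide 18 (not isolated)
Conditions: 13 (1.4 equiv), Zn dust (4 equiv, activated with BrCH2CH2Br and TMSCl), DMF, rt to 40 °C; then 17 (1.0 equiv), Pd2(dba)3 (2.5 mol%), SPhos (10 mol%), 45 °C
Reagents that add atoms: none
Why: Zinc insertion into the primary C–I bond followed by Negishi cross-coupling on zerovalent palladium with a bulky biarylphosphine should join the sp3 carbon to the di-ortho-substituted aryl iodide under neutral conditions that tolerate both enone systems and the acetal, and the stereocenter β to zinc is not involved.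

Step 9
Reactants: 19 7-methoxy-5-(methoxymethoxy)-2-methyl-6-[(2R)-2-[(2S)-2-methyl-4-oxo-3,4-dihydro-2H-pyran-6-yl]propyl]-4H-chromen-4-one
Product: 20 5-hydroxy-7-methoxy-2-methyl-6-[(2R)-2-[(2S)-2-methyl-4-oxo-3,4-dihydro-2H-pyran-6-yl]propyl]-4H-chromen-4-one (CNP0231471.1)
Conditions: HCl (1.25 M in MeOH), THF, 0 °C to rt
Reagents that add atoms: none
Why: Acid-catalysed acetal cleavage of the methoxymethyl ether is assisted by the peri carbonyl and is run under acidic, not basic, conditions so that the dihydropyranone and both stereocenters should be preserved.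

Compound list
1 | methyl (R)-3-hydroxy-2-methylpropanoate | OC[C@@H](C)C(=O)OC | starting material
2 | methyl (R)-3-[(tert-butyldimethylsilyl)oxy]-2-methylpropanoate | CC(C)(C)[Si](C)(C)OC[C@@H](C)C(=O)OC | intermediate
3 | (R)-3-[(tert-butyldimethylsilyl)oxy]-2-methylpropanal | CC(C)(C)[Si](C)(C)OC[C@@H](C)C=O | intermediate
4 | (S)-tert-butyldimethyl[(2-methylbut-3-yn-1-yl)oxy]silane | CC(C)(C)[Si](C)(C)OC[C@@H](C)C#C | intermediate
5 | ethyl (S)-3-hydroxybutanoate | CCOC(=O)C[C@H](C)O | starting material
6 | (S)-3-hydroxy-N-methoxy-N-methylbutanamide | CON(C)C(=O)C[C@H](C)O | intermediate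
7 | [(S)-4-[(tert-butyldimethylsilyl)oxy]-3-methylbut-1-yn-1-yl]lithium | CC(C)(C)[Si](C)(C)OC[C@@H](C)C#C[Li] | intermediate
8 | chloromagnesium (S)-4-[methoxy(methyl)amino]-4-oxobutan-2-olate | CON(C)C(=O)C[C@H](C)O[Mg]Cl | intermediate
9 | lithium chloromagnesium dialkoxide of (2S,7S)-8-[(tert-butyldimethylsilyl)oxy]-4-[methoxy(methyl)amino]-7-methyloct-5-yne-2,4-diol (both C4 epimers) | CC(C)(C)[Si](C)(C)OC[C@@H](C)C#CC(O[Li])(N(C)OC)C[C@H](C)O[Mg]Cl | intermediate
10 | (2S,7S)-8-[(tert-butyldimethylsilyl)oxy]-2-hydroxy-7-methyloct-5-yn-4-one | CC(C)(C)[Si](C)(C)OC[C@@H](C)C#CC(=O)C[C@H](C)O | intermediate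
11 | (S)-6-[(R)-1-[(tert-butyldimethylsilyl)oxy]propan-2-yl]-2-methyl-2,3-dihydro-4H-pyran-4-one | CC(C)(C)[Si](C)(C)OC[C@@H](C)C1=CC(=O)C[C@H](C)O1 | intermediate
12 | (S)-6-[(R)-1-hydroxypropan-2-yl]-2-methyl-2,3-dihydro-4H-pyran-4-one | OC[C@@H](C)C1=CC(=O)C[C@H](C)O1 | intermediate
13 | (S)-6-[(S)-1-iodopropan-2-yl]-2-methyl-2,3-dihydro-4H-pyran-4-one | IC[C@@H](C)C1=CC(=O)C[C@H](C)O1 | intermediate
14 | eugenin (5-hydroxy-7-methoxy-2-methyl-4H-chromen-4-one) | COc1cc2oc(C)cc(=O)c2c(O)c1 | starting material
15 | 5-hydroxy-6-iodo-7-methoxy-2-methyl-4H-chromen-4-one | COc1cc2oc(C)cc(=O)c2c(O)c1I | intermediate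
16 | sodium 6-iodo-7-methoxy-2-methyl-4-oxo-4H-chromen-5-olate | COc1cc2oc(C)cc(=O)c2c(O[Na])c1I | intermediate
17 | 6-iodo-7-methoxy-5-(methoxymethoxy)-2-methyl-4H-chromen-4-one | COc1cc2oc(C)cc(=O)c2c(OCOC)c1I | intermediate
18 | [(2S)-2-[(2S)-2-methyl-4-oxo-3,4-dihydro-2H-pyran-6-yl]propyl]zinc iodide | I[Zn]C[C@@H](C)C1=CC(=O)C[C@H](C)O1 | intermediate
19 | 7-methoxy-5-(methoxymethoxy)-2-methyl-6-[(2R)-2-[(2S)-2-methyl-4-oxo-3,4-dihydro-2H-pyran-6-yl]propyl]-4H-chromen-4-one | COc1cc2oc(C)cc(=O)c2c(OCOC)c1C[C@@H](C)C1=CC(=O)C[C@H](C)O1 | intermediate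
20 | 5-hydroxy-7-methoxy-2-methyl-6-[(2R)-2-[(2S)-2-methyl-4-oxo-3,4-dihydro-2H-pyran-6-yl]propyl]-4H-chromen-4-one | COc1cc2oc(C)cc(=O)c2c(O)c1C[C@@H](C)C1=CC(=O)C[C@H](C)O1 | target

Total step count: 9. Longest linear sequence: 6 steps (steps 1, 2, 4, 5, 8, 9).

Steps most likely to fail

Step 8. Zinc insertion into 13 may be slow, or organozinc 18 may be lost by protonation or by addition to the vinylogous ester before it transmetalates to the hindered, di-ortho-substituted arylpalladium, so that reduction and homocoupling take over. The fallback drops the organometallic reagent altogether. Iodides 13 and 17 are joined directly as two electrophiles by nickel-catalysed reductive cross-electrophile coupling (NiI2, 4,4'-di-tert-butyl-2,2'-bipyridine, NaI, pyridine, Mn powder, DMPU, 60 °C). In this mode the aryl iodide adds to low-valent nickel and the alkyl iodide enters as a radical. The fallback sets out from 13 and 17, comes back to the route at 19 and makes no new compound.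

Step 4. The addition itself is expected to be reliable, but the protic one-flask stage may stall at solvent adducts of the ynone, or desilylation and ring closure may run out of step and give mixtures. The fallback separates the events and changes the mode of activation. The addition of 7 to 8 is quenched cold with aqueous citric acid and hydroxy ynone 10 is isolated. It is cycloisomerized with a carbophilic catalyst of monovalent gold (Ph3PAuNTf2, CH2Cl2, rt) to silyl ether 11, which is desilylated with HF·pyridine (THF, 0 °C) to 12. The fallback sets out from 4 and 6, comes back at 12 and makes no compound outside the list.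

Step 2. Over-reduction of the ester to the alcohol, or partial loss of configuration at the α-carbon of aldehyde 3 in basic methanol, may erode material or optical purity. The fallback avoids basic methanol. Ester 2 is reduced fully with LiBH4 (THF, MeOH) to (S)-3-[(tert-butyldimethylsilyl)oxy]-2-methylpropan-1-ol F1, which is oxidized under Swern conditions ((COCl)2, DMSO, i-Pr2NEt, –78 °C) to 3. The aldehyde is used cold at once in a Corey–Fuchs sequence: CBr4 and PPh3 (CH2Cl2, 0 °C) give (S)-tert-butyl[(4,4-dibromo-2-methylbut-3-en-1-yl)oxy]dimethylsilane F2, and n-BuLi (2.1 equiv, THF, –78 °C) followed by aqueous quench gives the alkyne. The fallback sets out from 2 and comes back at 4.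

Further compounds
F0 | step 8 | none | none
F0 | step 4 | none | none
F1 | step 2 | (S)-3-[(tert-butyldimethylsilyl)oxy]-2-methylpropan-1-ol | CC(C)(C)[Si](C)(C)OC[C@@H](C)CO
F2 | step 2 | (S)-tert-butyl[(4,4-dibromo-2-methylbut-3-en-1-yl)oxy]dimethylsilane | CC(C)(C)[Si](C)(C)OC[C@@H](C)C=C(Br)Br
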